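**Plan**
Numbering: ring A with C7–C9 is the guaiacylglycerol unit; ring B with C7'–C9' and ring C with C7''–C9'' form the furofuran; O1 is the ring oxygen between C7' and C9''.
Retrosynthesis cuts the two O-allyl bonds, then C7–C8 (anti-aldol) and O–C8 (phenol alkylation), then C7''–C8'' together with C9''–H (Prins closure with hydride), then the acetal O–C7'' bond, and last C7'–C8' (syn-aldol), the enol ether being traced back to a terminal alkene.
Forward, the 2,3-dihydrofuran ring (O1, C7', C8', C8'', C9'') is made first, the second tetrahydrofuran ring (C7'', O, C9', C8', C8'') closes in the key step, and the glycerol chain is joined last through the ring B phenol.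
Enabling feature: C8'' is the β-carbon of the cyclic enol ether O1–C9''=C8'' in the ring that already holds C7' and C8', and it is also the neighbour of benzylic C7''; an oxocarbenium at C7'', tethered through O–C9' to C8', can therefore close the second ring at C7''–C8''.
Stereochemistry: C7'/C8' from an Evans syn-aldol ((R)-auxiliary); C8'' from C8' through the obligatory cis ring fusion; C7'' by acid equilibration to the diequatorial furofuran; C7/C8 from a magnesium-catalysed anti-aldol ((S)-auxiliary).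

Key step: step 10

Remark: the Prins closure is taken to put the ring C aryl mainly on the concave face (the usual kinetic outcome of acetal–dihydrofuran closures with electron-rich aryl groups); step 11 equilibrates this centre, so the route holds whichever C7'' epimer forms first.

Step 1
Reactants: 1 (R)-4-benzyloxazolidin-2-one; 2 pent-4-enoyl chloride
Product: 3 (R)-4-benzyl-3-(pent-4-enoyl)oxazolidin-2-one
Conditions: Et3N, DMAP (cat.), CH2Cl2, 0 °C → rt
Reagents that add atoms: none
Why: N-acylation of an oxazolidinone with an acid chloride under DMAP catalysis is routine and creates no stereocentre.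

Step 2
Reactants: 4 vanillin
Product: 5 4-formyl-2-methoxyphenyl 4-methylbenzenesulfonate
Conditions: TsCl, Et3N, DMAP (cat.), CH2Cl2, 0 °C → rt
Reagents that add atoms: 4-toluenesulfonyl chloride, Cc1ccc(S(=O)(=O)Cl)cc1
Why: Sulfonylation of a phenol; the electron-poor sulfonate later keeps the benzylic C7'–O1 bond of ring B from ionising under Lewis acid.

Step 3
Reactants: 3 (R)-4-benzyl-3-(pent-4-enoyl)oxazolidin-2-one; 5 4-formyl-2-methoxyphenyl 4-methylbenzenesulfonate
Product: 8 (R)-4-benzyl-3-[(2R)-2-[(R)-hydroxy(3-methoxy-4-tosyloxyphenyl)methyl]pent-4-enoyl]oxazolidin-2-one, via boron enolate 6 (not isolated), via boron aldolate 7 (not isolated)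
Conditions: Bu2BOTf, iPr2NEt, CH2Cl2, −78 → 0 °C; 5, −78 → 0 °C; H2O2, pH 7 buffer, MeOH, 0 °C
Reagents that add atoms: none
Why: Evans syn-aldol, in which the (Z)-boron enolate reacts through a chair transition state with the aldehyde on the enolate face away from the benzyl group of the (R)-auxiliary, setting C8' and C7' as the 2R,3R syn pair.

Step 4
Reactants: 8 syn-aldol adduct
Product: 10 (R)-4-benzyl-3-[(2R,3R)-5-hydroxy-2-(3-methoxy-4-tosyloxyphenyl)tetrahydrofuran-3-carbonyl]oxazolidin-2-one (lactol as anomer mixture), via ozonide 9 (not isolated)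
Conditions: O3, CH2Cl2, −78 °C; PPh3, −78 °C → rt
Reagents that add atoms: ozone, [O-][O+]=O
Why: Ozonolysis with reductive work-up gives the aldehyde, which the benzylic hydroxyl (the only one present, since the auxiliary is still on) captures as the five-membered lactol, so the ring oxygen is unambiguously the one on C7'.

Step 5
Reactants: 10 lactol
Product: 12 (R)-4-benzyl-3-[(2R,3R)-2-(3-methoxy-4-tosyloxyphenyl)-2,3-dihydrofuran-3-carbonyl]oxazolidin-2-one, via anomeric mesylate 11 (not isolated)
Conditions: MsCl, Et3N, CH2Cl2, −30 °C → rt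
Reagents that add atoms: none
Why: Dehydration of a lactol by anomeric sulfonylation and base-induced elimination gives the cyclic enol ether; the trans 2,3-relationship is not touched.

Step 6
Reactants: 12 dihydrofuran imide
Product: 13 [(2R,3S)-2-(3-methoxy-4-tosyloxyphenyl)-2,3-dihydrofuran-3-yl]methanol
Conditions: LiBH4, MeOH (1 equiv), THF, 0 °C
Reagents that add atoms: none
Why: Reductive cleavage of the N-acyloxazolidinone with LiBH4 frees the primary alcohol and returns the auxiliary, leaving the enol ether and the aryl sulfonate intact.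

Step 7
Reactants: 4 vanillin
Product: 14 4-(allyloxy)-3-methoxybenzaldehyde
Conditions: allyl bromide, K2CO3, DMF, rt
Reagents that add atoms: allyl bromide, C=CCBr
Why: Williamson ether synthesis on the phenol; the allyl ether is chosen because its final removal needs neither acid nor hydrogen.

Step 8
Reactants: 14 4-(allyloxy)-3-methoxybenzaldehyde
Product: 15 4-(allyloxy)-3-methoxybenzaldehyde dimethyl acetal
Conditions: HC(OMe)3, MeOH, PPTS (cat.), rt; Et3N quench
Reagents that add atoms: trimethyl orthoformate, COC(OC)OC; methanol, CO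
Why: Acid-catalysed acetalisation driven by the orthoformate as water scavenger.

Step 9
Reactants: 13 dihydrofuran alcohol; 15 dimethyl acetal
Product: 17 (2R,3S)-3-{[(4-allyloxy-3-methoxyphenyl)(methoxy)methoxy]methyl}-2-(3-methoxy-4-tosyloxyphenyl)-2,3-dihydrofuran (mixed methyl acetal as both acetal epimers), via collidinium salt 16 (not isolated)
Conditions: 15 (2 equiv), TESOTf (1.8 equiv), 2,4,6-collidine (3 equiv), CH2Cl2, 0 °C; then 13, 0 °C → rt
Reagents that add atoms: none
Why: Mixed-acetal formation by acetal exchange through a pyridinium-type salt: the silyl triflate and collidine turn the dimethyl acetal into the N-(α-methoxybenzyl)collidinium salt, which the primary alcohol displaces under buffered conditions that spare the enol ether; the acetal carbon forms as a mixture, which does not matter.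

Step 10
Reactants: 17 mixed methyl acetal
Product: 20 7''-epimer of O-allyl-O'-tosyl-(−)-pinoresinol (7'R,8'S,8''S,7''S; ring B aryl exo; ring C aryl endo), via aryl oxocarbenium triflate 18 (not isolated), via bicyclic oxocarbenium triflate 19 (not isolated)
Conditions: TMSOTf (0.3 equiv), Et3SiH (2 equiv), 2,6-di-tert-butyl-4-methylpyridine (0.1 equiv), CH2Cl2, −78 °C; Et3N quench
Reagents that add atoms: none
Why: TMSOTf removes the methoxy group of 17 to give the (E)-aryl oxocarbenium 18, the enol ether carbon C8'' attacks C7'' to form the C7''–C8'' bond and the second tetrahydrofuran ring, and Et3SiH delivers hydride to the new ring oxocarbenium 19 at C9'', where no stereocentre arises (the acetal configuration is lost on ionisation). The closest known reactions are the Lewis-acid cyclisation of aryl acetals onto 3-(hydroxymethyl)-2,3-dihydrofurans and the silane reduction of the furofuranyl cations so formed, run here as one Prins-type cyclisation with hydride termination. The five-membered ring closes exo with respect to the C8''=C9'' bond and endo with respect to the C7''=O+ bond. C8'' is controlled by C8': the two-atom tether O–C9' reaches only the enol ether face that carries C9', so the ring fusion is cis. C7'' is controlled by the approach of the planar (E)-oxocarbenium, which is expected to stack its aryl group over the enol ether and so place it cis to C9'' (endo, 7''S); as this centre is equilibrated in step 11, the step needs only the cis fusion and chemoselectivity. Chemoselectivity is secured by the intramolecular closure outrunning hydride transfer to the stabilised cation 18, by the hindered pyridine, which keeps acid from protonating the enol ether, and by the ring B tosylate, which keeps the C7'–O1 bond from ionising.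

Step 11
Reactants: 20 7''-epimer (ring C aryl endo)
Product: 22 O-allyl-O'-tosyl-(−)-pinoresinol (7'R,8'S,8''S,7''R; both aryl groups exo; tosylate on ring B; allyl ether on ring C), via ring-opened benzylic cation 21 (not isolated)
Conditions: BF3·OEt2 (0.2 equiv), CH2Cl2 (dilute), 0 °C; Et3N quench; recovered 20 resubmitted
Reagents that add atoms: none
Why: Acid-catalysed epimerisation of a furofuran at a benzylic ether carbon: BF3 reversibly opens the C7''–O bond to the 4-alkoxybenzyl cation 21 (C7' cannot ionise because ring B carries the tosylate), reclosure from either face equilibrates C7'' under thermodynamic control, and since the diequatorial isomer 22 should be favoured only modestly, unchanged 20 is separated and recycled.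

Step 12
Reactants: 22 O-allyl-O'-tosyl-(−)-pinoresinol
Product: 23 (−)-pinoresinol mono-allyl ether (ring B phenol free; ring C phenol allylated; 7'R,8'S,8''S,7''R)
Conditions: KOH, MeOH/THF/H2O, 50 °C; aq. NH4Cl
Reagents that add atoms: none
Why: Alkaline cleavage of the aryl sulfonate (hydroxide attacks sulfur) releases the ring B phenol; the allyl ether and the benzylic ethers are inert to base.

Step 13
Reactants: 24 (S)-4-benzyloxazolidin-2-one; 25 bromoacetyl bromide
Product: 27 (S)-4-benzyl-3-(2-bromoacetyl)oxazolidin-2-one, via lithium oxazolidinide 26 (not isolated)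
Conditions: n-BuLi, THF, −78 °C; then 25, −78 °C
Reagents that add atoms: none
Why: N-acylation of the lithiated oxazolidinone; at −78 °C the acyl bromide reacts in preference to the alkyl bromide.

Step 14
Reactants: 23 (−)-pinoresinol mono-allyl ether; 27 (S)-4-benzyl-3-(2-bromoacetyl)oxazolidin-2-one
Product: 28 (S)-4-benzyl-3-[2-(aryloxy)acetyl]oxazolidin-2-one (aryloxy is the ring B oxygen of 23)
Conditions: K2CO3, MeCN, rt
Reagents that add atoms: none
Why: Williamson ether synthesis with an α-bromo imide, an activated SN2 electrophile, under mild carbonate conditions that leave the imide intact.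

Step 15
Reactants: 28 aryloxyacetyl imide; 14 4-(allyloxy)-3-methoxybenzaldehyde
Product: 30 (S)-4-benzyl-3-[(2R,3R)-3-(4-allyloxy-3-methoxyphenyl)-3-hydroxy-2-(aryloxy)propanoyl]oxazolidin-2-one (anti), via trimethylsilyl ether 29 (not isolated)
Conditions: MgCl2 (0.2 equiv), Et3N, TMSCl, EtOAc, rt; then citric acid, MeOH, 0 °C
Reagents that add atoms: none
Why: Magnesium chloride-catalysed anti-aldol of an N-acyloxazolidinone with silyl trapping: the magnesium-chelated (Z)-enolate adds to the aromatic aldehyde on the face away from the benzyl group of the (S)-auxiliary through a boat-like transition state, which sets the aryloxy-bearing carbon and the carbinol carbon in the anti (erythro) relationship with the absolute sense needed for 8S and 7R; mild methanolysis then removes the silyl group.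

Step 16
Reactants: 30 anti-aldol adduct
Product: 31 (1R,2S)-1-(4-allyloxy-3-methoxyphenyl)-2-(aryloxy)propane-1,3-diol (bis-allyl ether of the target)
Conditions: LiBH4, MeOH (1 equiv), THF, 0 °C
Reagents that add atoms: none
Why: Reductive cleavage of the imide with LiBH4 gives the 1,3-diol and returns the auxiliary without touching a stereocentre.

Step 17
Reactants: 31 bis-allyl ether
Product: 32 CNP0172915.1 (erythro-(7R,8S)-guaiacylglycerol 8-O-4' ether of (−)-pinoresinol)
Conditions: Pd(PPh3)4 (5 mol %), morpholine, THF, rt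
Reagents that add atoms: none
Why: Tsuji–Trost-type deallylation with zerovalent palladium transfers both allyl groups to morpholine under neutral conditions, sparing the benzylic ethers and the benzylic alcohol that hydrogenolysis or acid would endanger.

**Compound list**
1 | (R)-4-benzyloxazolidin-2-one | O=C1N[C@H](Cc2ccccc2)CO1 | starting material
2 | pent-4-enoyl chloride | C=CCCC(=O)Cl | starting material
3 | (R)-4-benzyl-3-(pent-4-enoyl)oxazolidin-2-one | C=CCCC(=O)N1[C@H](Cc2ccccc2)COC1=O | intermediate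
4 | vanillin | COc1cc(C=O)ccc1O | starting material
5 | 4-formyl-2-methoxyphenyl 4-methylbenzenesulfonate | COc1cc(C=O)ccc1OS(=O)(=O)c1ccc(C)cc1 | intermediate
6 | dibutylboron (Z)-enolate of 3 | C=CC/C=C(\OB(CCCC)CCCC)N1[C@H](Cc2ccccc2)COC1=O | intermediate
7 | dibutylboron aldolate of 8 | C=CC[C@H]([C@@H](OB(CCCC)CCCC)c1ccc(OS(=O)(=O)c2ccc(C)cc2)c(OC)c1)C(=O)N1[C@H](Cc2ccccc2)COC1=O | intermediate
8 | (R)-4-benzyl-3-[(2R)-2-[(R)-hydroxy(3-methoxy-4-tosyloxyphenyl)methyl]pent-4-enoyl]oxazolidin-2-one | C=CC[C@H]([C@@H](O)c1ccc(OS(=O)(=O)c2ccc(C)cc2)c(OC)c1)C(=O)N1[C@H](Cc2ccccc2)COC1=O | intermediate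
9 | secondary ozonide (1,2,4-trioxolane) of 8 | C1(OCOO1)C[C@H]([C@@H](O)c1ccc(OS(=O)(=O)c2ccc(C)cc2)c(OC)c1)C(=O)N1[C@H](Cc2ccccc2)COC1=O | intermediate
10 | (R)-4-benzyl-3-[(2R,3R)-5-hydroxy-2-(3-methoxy-4-tosyloxyphenyl)tetrahydrofuran-3-carbonyl]oxazolidin-2-one, anomer mixture | COc1cc([C@@H]2OC(O)C[C@H]2C(=O)N2[C@H](Cc3ccccc3)COC2=O)ccc1OS(=O)(=O)c1ccc(C)cc1 | intermediate
11 | anomeric methanesulfonate of 10 | COc1cc([C@@H]2OC(OS(C)(=O)=O)C[C@H]2C(=O)N2[C@H](Cc3ccccc3)COC2=O)ccc1OS(=O)(=O)c1ccc(C)cc1 | intermediate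
12 | (R)-4-benzyl-3-[(2R,3R)-2-(3-methoxy-4-tosyloxyphenyl)-2,3-dihydrofuran-3-carbonyl]oxazolidin-2-one | COc1cc([C@@H]2OC=C[C@H]2C(=O)N2[C@H](Cc3ccccc3)COC2=O)ccc1OS(=O)(=O)c1ccc(C)cc1 | intermediate
13 | [(2R,3S)-2-(3-methoxy-4-tosyloxyphenyl)-2,3-dihydrofuran-3-yl]methanol | COc1cc([C@@H]2OC=C[C@H]2CO)ccc1OS(=O)(=O)c1ccc(C)cc1 | intermediate
14 | 4-(allyloxy)-3-methoxybenzaldehyde | C=CCOc1ccc(C=O)cc1OC | intermediate
15 | 4-(allyloxy)-3-methoxybenzaldehyde dimethyl acetal | C=CCOc1ccc(C(OC)OC)cc1OC | intermediate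
16 | 1-[(4-allyloxy-3-methoxyphenyl)(methoxy)methyl]-2,4,6-trimethylpyridinium triflate | COC(c1ccc(OCC=C)c(OC)c1)[n+]1c(C)cc(C)cc1C.[O-]S(=O)(=O)C(F)(F)F | intermediate
17 | (2R,3S)-3-{[(4-allyloxy-3-methoxyphenyl)(methoxy)methoxy]methyl}-2-(3-methoxy-4-tosyloxyphenyl)-2,3-dihydrofuran, both acetal epimers | COc1cc([C@@H]2OC=C[C@H]2COC(OC)c2ccc(OCC=C)c(OC)c2)ccc1OS(=O)(=O)c1ccc(C)cc1 | intermediate
18 | (E)-aryl oxocarbenium triflate from 17 (cation at C7'') | COc1cc([C@@H]2OC=C[C@H]2C/[O+]=C/c2ccc(OCC=C)c(OC)c2)ccc1OS(=O)(=O)c1ccc(C)cc1.[O-]S(=O)(=O)C(F)(F)F | intermediate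
19 | cis-fused bicyclic oxocarbenium triflate (O1=C9'' cation, ring C aryl endo) | COc1cc([C@@H]2[O+]=C[C@@H]3[C@H]2CO[C@@H]3c2ccc(OCC=C)c(OC)c2)ccc1OS(=O)(=O)c1ccc(C)cc1.[O-]S(=O)(=O)C(F)(F)F | intermediate
20 | 7''-epimer of O-allyl-O'-tosyl-(−)-pinoresinol (7'R,8'S,8''S,7''S; ring C aryl endo) | COc1cc([C@@H]2OC[C@@H]3[C@H]2CO[C@@H]3c2ccc(OCC=C)c(OC)c2)ccc1OS(=O)(=O)c1ccc(C)cc1 | intermediate
21 | ring-opened C7'' benzylic cation with C9'-O-trifluoroborate (zwitterion) | COc1cc([C@@H]2OC[C@@H]([CH+]c3ccc(OCC=C)c(OC)c3)[C@H]2CO[B-](F)(F)F)ccc1OS(=O)(=O)c1ccc(C)cc1 | intermediate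
22 | O-allyl-O'-tosyl-(−)-pinoresinol (7'R,8'S,8''S,7''R; tosylate on ring B, allyl ether on ring C) | COc1cc([C@@H]2OC[C@@H]3[C@H]2CO[C@H]3c2ccc(OCC=C)c(OC)c2)ccc1OS(=O)(=O)c1ccc(C)cc1 | intermediate
23 | (−)-pinoresinol mono-allyl ether (ring B phenol free) | COc1cc([C@@H]2OC[C@@H]3[C@H]2CO[C@H]3c2ccc(OCC=C)c(OC)c2)ccc1O | intermediate
24 | (S)-4-benzyloxazolidin-2-one | O=C1N[C@@H](Cc2ccccc2)CO1 | starting material
25 | bromoacetyl bromide | BrCC(Br)=O | starting material
26 | lithium (S)-4-benzyl-2-oxooxazolidin-3-ide | [Li+].O=C1[N-][C@@H](Cc2ccccc2)CO1 | intermediate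
27 | (S)-4-benzyl-3-(2-bromoacetyl)oxazolidin-2-one | BrCC(=O)N1[C@@H](Cc2ccccc2)COC1=O | intermediate
28 | (S)-4-benzyl-3-[2-(aryloxy)acetyl]oxazolidin-2-one, aryloxy = ring B oxygen of 23 | COc1cc([C@@H]2OC[C@@H]3[C@H]2CO[C@H]3c2ccc(OCC=C)c(OC)c2)ccc1OCC(=O)N1[C@@H](Cc2ccccc2)COC1=O | intermediate
29 | trimethylsilyl ether of 30 | COc1cc([C@@H](O[Si](C)(C)C)[C@H](C(=O)N2[C@@H](Cc3ccccc3)COC2=O)Oc2ccc([C@@H]3OC[C@@H]4[C@H]3CO[C@H]4c3ccc(OCC=C)c(OC)c3)cc2OC)ccc1OCC=C | intermediate
30 | (S)-4-benzyl-3-[(2R,3R)-3-(4-allyloxy-3-methoxyphenyl)-3-hydroxy-2-(aryloxy)propanoyl]oxazolidin-2-one (anti) | COc1cc([C@@H](O)[C@H](C(=O)N2[C@@H](Cc3ccccc3)COC2=O)Oc2ccc([C@@H]3OC[C@@H]4[C@H]3CO[C@H]4c3ccc(OCC=C)c(OC)c3)cc2OC)ccc1OCC=C | intermediate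
31 | (1R,2S)-1-(4-allyloxy-3-methoxyphenyl)-2-(aryloxy)propane-1,3-diol (bis-allyl ether of the target) | COc1cc([C@@H](O)[C@H](CO)Oc2ccc([C@@H]3OC[C@@H]4[C@H]3CO[C@H]4c3ccc(OCC=C)c(OC)c3)cc2OC)ccc1OCC=C | intermediate
32 | CNP0172915.1 | COc1cc([C@@H](O)[C@H](CO)Oc2ccc([C@@H]3OC[C@@H]4[C@H]3CO[C@H]4c3ccc(O)c(OC)c3)cc2OC)ccc1O | target

**Totals**
Total steps: 17. Longest linear sequence: 13 (steps 1, 3, 4, 5, 6, 9, 10, 11, 12, 14, 15, 16, 17).

**Steps most likely to fail**

Step 10. Hydride transfer to the open cation before ring closure, or protonation of the enol ether followed by its reduction, would divert material. The fallback separates cyclisation from reduction. From 17, TMSOTf (cat.) and the hindered pyridine without silane at −40 °C isomerise the mixed acetal: the released methoxy group captures the ring cation 19 to give the furofuranyl methyl acetal F1. Isolated F1 is then reduced with Et3SiH and BF3·OEt2 at −78 °C and rejoins the route at 20.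

Step 15. The anti selectivity or the facial control may erode because the aryloxy oxygen can join the magnesium chelate, and retro-aldol may occur before silylation. The fallback sets the relative configuration by a boron syn-aldol and corrects C7 by inversion. Lithiation of 1 gives the lithium salt F2, which with 25 gives (R)-4-benzyl-3-(2-bromoacetyl)oxazolidin-2-one F3. Alkylation of 23 with it (K2CO3, MeCN) gives the (R)-aryloxyacetyl imide F4. Bu2BOTf and iPr2NEt form the boron enolate F5, which adds 14 in an Evans syn-aldol through the boron aldolate F6 to give the syn adduct F7. LiBH4 gives the threo diol F8, and selective acetylation of the primary hydroxyl (AcCl, 2,4,6-collidine, −78 °C) gives the monoacetate F9. Mitsunobu esterification with 4-nitrobenzoic acid (PPh3, DIAD) inverts C7 to give the diester F10, and methanolysis (K2CO3, MeOH) removes both esters and rejoins the route at 31.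

Step 9. The alcohol may be silylated instead of exchanged, acid may add across the enol ether, or the labile mixed acetal may be lost on purification. The fallback brings in the acetal carbon at the ester oxidation level. Pinnick oxidation of 14 (NaClO2, NaH2PO4, 2-methylbut-2-ene) gives 4-(allyloxy)-3-methoxybenzoic acid F11, and Steglich esterification with 13 (DCC, DMAP) gives the ester F12. i-Bu2AlH at −78 °C gives the aluminium hemiacetal F13, which is acetylated in the same flask (Ac2O, pyridine, DMAP) to the α-acetoxy ether F14. F14 ionises with TMSOTf to the same cation 18 and, under the conditions of step 10, rejoins the route at 20.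

**Further compounds**
F1 | step 10 | furofuranyl methyl acetal (9''-methoxy derivative of 20, both anomers) | COc1cc([C@@H]2OC(OC)[C@@H]3[C@H]2CO[C@@H]3c2ccc(OCC=C)c(OC)c2)ccc1OS(=O)(=O)c1ccc(C)cc1
F2 | step 15 | lithium (R)-4-benzyl-2-oxooxazolidin-3-ide | [Li+].O=C1[N-][C@H](Cc2ccccc2)CO1
F3 | step 15 | (R)-4-benzyl-3-(2-bromoacetyl)oxazolidin-2-one | BrCC(=O)N1[C@H](Cc2ccccc2)COC1=O
F4 | step 15 | (R)-4-benzyl-3-[2-(aryloxy)acetyl]oxazolidin-2-one, aryloxy = ring B oxygen of 23 | COc1cc([C@@H]2OC[C@@H]3[C@H]2CO[C@H]3c2ccc(OCC=C)c(OC)c2)ccc1OCC(=O)N1[C@H](Cc2ccccc2)COC1=O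
F5 | step 15 | dibutylboron (Z)-enolate of F4 | COc1cc([C@@H]2OC[C@@H]3[C@H]2CO[C@H]3c2ccc(OCC=C)c(OC)c2)ccc1O/C=C(\OB(CCCC)CCCC)N1[C@H](Cc2ccccc2)COC1=O
F6 | step 15 | dibutylboron aldolate of F7 | COc1cc([C@H](OB(CCCC)CCCC)[C@H](C(=O)N2[C@H](Cc3ccccc3)COC2=O)Oc2ccc([C@@H]3OC[C@@H]4[C@H]3CO[C@H]4c3ccc(OCC=C)c(OC)c3)cc2OC)ccc1OCC=C
F7 | step 15 | (R)-4-benzyl-3-[(2R,3S)-3-(4-allyloxy-3-methoxyphenyl)-3-hydroxy-2-(aryloxy)propanoyl]oxazolidin-2-one (syn) | COc1cc([C@H](O)[C@H](C(=O)N2[C@H](Cc3ccccc3)COC2=O)Oc2ccc([C@@H]3OC[C@@H]4[C@H]3CO[C@H]4c3ccc(OCC=C)c(OC)c3)cc2OC)ccc1OCC=C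
F8 | step 15 | (1S,2S)-1-(4-allyloxy-3-methoxyphenyl)-2-(aryloxy)propane-1,3-diol (threo) | COc1cc([C@H](O)[C@H](CO)Oc2ccc([C@@H]3OC[C@@H]4[C@H]3CO[C@H]4c3ccc(OCC=C)c(OC)c3)cc2OC)ccc1OCC=C
F9 | step 15 | primary acetate of F8 | COc1cc([C@H](O)[C@H](COC(C)=O)Oc2ccc([C@@H]3OC[C@@H]4[C@H]3CO[C@H]4c3ccc(OCC=C)c(OC)c3)cc2OC)ccc1OCC=C
F10 | step 15 | (1R,2S)-3-acetoxy-1-(4-allyloxy-3-methoxyphenyl)-2-(aryloxy)propyl 4-nitrobenzoate | COc1cc([C@@H](OC(=O)c2ccc([N+](=O)[O-])cc2)[C@H](COC(C)=O)Oc2ccc([C@@H]3OC[C@@H]4[C@H]3CO[C@H]4c3ccc(OCC=C)c(OC)c3)cc2OC)ccc1OCC=C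
F11 | step 9 | 4-(allyloxy)-3-methoxybenzoic acid | C=CCOc1ccc(C(=O)O)cc1OC
F12 | step 9 | [(2R,3S)-2-(3-methoxy-4-tosyloxyphenyl)-2,3-dihydrofuran-3-yl]methyl 4-(allyloxy)-3-methoxybenzoate | COc1cc([C@@H]2OC=C[C@H]2COC(=O)c2ccc(OCC=C)c(OC)c2)ccc1OS(=O)(=O)c1ccc(C)cc1
F13 | step 9 | diisobutylaluminium hemiacetal alkoxide of F12 | COc1cc([C@@H]2OC=C[C@H]2COC(O[Al](CC(C)C)CC(C)C)c2ccc(OCC=C)c(OC)c2)ccc1OS(=O)(=O)c1ccc(C)cc1
F14 | step 9 | α-acetoxy ether (acetoxy analogue of 17, both epimers) | COc1cc([C@@H]2OC=C[C@H]2COC(OC(C)=O)c2ccc(OCC=C)c(OC)c2)ccc1OS(=O)(=O)c1ccc(C)cc1
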